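**Retrosynthetic overview**
- The target is traced back to a lactol with a 6β,7β-diol: the last two operations are oxidation of the allylic 7-OH to the enone and of the lactol to the lactone.
- The C13 tertiary carbinol comes from Sharpless epoxidation (D-(−)-DET) of a (12E)-allylic alcohol, followed by hydride opening of the epoxide at C12.
- Key disconnection C12–C13: intermolecular aldol addition of the lithium enolate of methyl 4,4-dimethoxybutanoate (C13–C16) to a C12 aldehyde carrying the complete, protected ring-B oxidation pattern, then dehydration.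
- The 6β-OH/7-O/Δ8 pattern is installed early on a (+)-sclareolide-derived Δ8 pivalate: allylic oxidation at C7, silyl dienol ether, hydroboration at C6, oxidation to the 6-ketone and α-face hydride reduction.
- Ring order: rings A/B are taken intact from (+)-sclareolide (its lactone is opened); the only ring built is the butanolide, closed last (a transient acetonide and epoxide appear in between).

Assumption: (+)-sclareolide counts as a cheap commercial chiral-pool starting material; labdane numbering is used throughout (β = same face as the C10 methyl, α = opposite face).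

**Step 1**
Reactants: 1 (+)-sclareolide
Product: 2 13,14,15,16-tetranorlabdane-8α,12-diol
Conditions: LiAlH4, THF, 0 °C → reflux; Fieser work-up
Reagents that add atoms: none
Why: LiAlH4 reduction of the lactone gives the diol and leaves the four ring stereocentres of sclareolide untouched.

**Step 2**
Reactants: 2 13,14,15,16-tetranorlabdane-8α,12-diol
Product: 3 8α-hydroxy-13,14,15,16-tetranorlabdan-12-yl pivalate
Conditions: PivCl, pyridine, DMAP (cat.), CH2Cl2, 0 °C → rt
Reagents that add atoms: pivaloyl chloride CC(C)(C)C(=O)Cl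
Why: Selective esterification of the primary alcohol, since the tertiary 8α-OH does not acylate under these conditions.

**Step 3**
Reactants: 3 8α-hydroxy-13,14,15,16-tetranorlabdan-12-yl pivalate
Product: 4 13,14,15,16-tetranorlabd-8-en-12-yl pivalate
Conditions: PPh3, I2, CH2Cl2, rt
Reagents that add atoms: none
Why: PPh3/I2 dehydration of the tertiary alcohol under equilibrating (HI) conditions gives the thermodynamically favoured tetrasubstituted Δ8(9) alkene.

**Step 4**
Reactants: 4 13,14,15,16-tetranorlabd-8-en-12-yl pivalate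
Product: 5 7-oxo-13,14,15,16-tetranorlabd-8-en-12-yl pivalate
Conditions: CrO3, 3,5-dimethylpyrazole, CH2Cl2, −20 °C → 0 °C
Reagents that add atoms: chromium trioxide O=[Cr](=O)=O
Why: Chromium(VI) allylic oxidation attacks the accessible ring allylic methylene C7 of the Δ8 alkene and gives the conjugated enone.

**Step 5**
Reactants: 5 7-oxo-13,14,15,16-tetranorlabd-8-en-12-yl pivalate
Product: 7 7-(tert-butyldimethylsilyloxy)-13,14,15,16-tetranorlabda-6,8-dien-12-yl pivalate, via lithium dienolate 6 (not isolated)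
Conditions: LDA, THF, −78 °C; TBSOTf, −78 °C → 0 °C; Et3N quench
Reagents that add atoms: tert-butyldimethylsilyl triflate CC(C)(C)[Si](C)(C)OS(=O)(=O)C(F)(F)F
Why: Kinetic α'-deprotonation at C6 followed by O-silylation gives the cross-conjugated silyl dienol ether (enolate trapping).

**Step 6**
Reactants: 7 7-(tert-butyldimethylsilyloxy)-13,14,15,16-tetranorlabda-6,8-dien-12-yl pivalate
Product: 9 6α-hydroxy-7β-(tert-butyldimethylsilyloxy)-13,14,15,16-tetranorlabd-8-en-12-yl pivalate, via 6α-alkylborane 8 (not isolated)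
Conditions: BH3·THF, THF, 0 °C → rt; then NaOH, H2O2, 0 °C
Reagents that add atoms: hydrogen peroxide OO
Why: Hydroboration–oxidation of the electron-rich enol-ether double bond places boron on C6 by syn addition from the α-face (the β-face is blocked by the axial C4β and C10β methyls), which sets 6α-OH and 7β-OTBS and leaves the hindered tetrasubstituted Δ8 alkene alone.

**Step 7**
Reactants: 9 6α-hydroxy-7β-(tert-butyldimethylsilyloxy)-13,14,15,16-tetranorlabd-8-en-12-yl pivalate
Product: 10 6-oxo-7β-(tert-butyldimethylsilyloxy)-13,14,15,16-tetranorlabd-8-en-12-yl pivalate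
Conditions: Dess–Martin periodinane, NaHCO3, CH2Cl2, 0 °C → rt
Reagents that add atoms: none
Why: Buffered Dess–Martin oxidation gives the 6-ketone without epimerising C5/C7 or moving the β,γ-double bond.

**Step 8**
Reactants: 10 6-oxo-7β-(tert-butyldimethylsilyloxy)-13,14,15,16-tetranorlabd-8-en-12-yl pivalate
Product: 11 7β-(tert-butyldimethylsilyloxy)-13,14,15,16-tetranorlabd-8-ene-6β,12-diol
Conditions: LiAlH4, THF, −20 °C → 0 °C
Reagents that add atoms: none
Why: Hydride reduction attacks the C6 ketone from the open α-face (the β-face is shielded by the 1,3-diaxial C4β/C10β methyls), which sets the axial 6β-OH, and the same reagent cleaves the pivalate.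

**Step 9**
Reactants: 11 7β-(tert-butyldimethylsilyloxy)-13,14,15,16-tetranorlabd-8-ene-6β,12-diol
Product: 12 13,14,15,16-tetranorlabd-8-ene-6β,7β,12-triol
Conditions: TBAF, THF, rt
Reagents that add atoms: none
Why: Fluoride desilylation frees the 7β-OH under non-acidic conditions that do not ionise the allylic alcohol.

**Step 10**
Reactants: 12 13,14,15,16-tetranorlabd-8-ene-6β,7β,12-triol
Product: 13 6β,7β-(isopropylidenedioxy)-13,14,15,16-tetranorlabd-8-en-12-ol
Conditions: 2,2-dimethoxypropane, PPTS (cat.), acetone, rt; then MeOH, 10 min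
Reagents that add atoms: 2,2-dimethoxypropane COC(C)(C)OC
Why: Acetalisation of the cis-6β,7β-diol gives the five-membered acetonide, and the short methanol treatment cleaves any mixed acetal on the primary alcohol.

**Step 11**
Reactants: 13 6β,7β-(isopropylidenedioxy)-13,14,15,16-tetranorlabd-8-en-12-ol
Product: 14 6β,7β-(isopropylidenedioxy)-13,14,15,16-tetranorlabd-8-en-12-al
Conditions: Dess–Martin periodinane, NaHCO3, CH2Cl2, 0 °C; used at once
Reagents that add atoms: none
Why: Neutral Dess–Martin oxidation gives the β,γ-unsaturated aldehyde without conjugating it.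

**Step 12**
Reactants: 14 6β,7β-(isopropylidenedioxy)-13,14,15,16-tetranorlabd-8-en-12-al; 15 methyl 4,4-dimethoxybutanoate
Product: 17 methyl 12-hydroxy-15,15-dimethoxy-6β,7β-(isopropylidenedioxy)labd-8-en-16-oate (C12/C13 diastereomer mixture), via lithium ester enolate 16 (not isolated)
Conditions: 15, LDA, THF, −78 °C, 30 min; then 14, −78 °C, 30 min; AcOH quench at −78 °C
Reagents that add atoms: none
Why: Intermolecular aldol addition of the lithium ester enolate to the aldehyde at −78 °C forms the C12–C13 bond faster than proton transfer, and the two new centres need no control because both are erased in the next step.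

**Step 13**
Reactants: 17 methyl 12-hydroxy-15,15-dimethoxy-6β,7β-(isopropylidenedioxy)labd-8-en-16-oate
Product: 19 methyl (12E)-15,15-dimethoxy-6β,7β-(isopropylidenedioxy)labda-8,12-dien-16-oate, via C12 mesylate 18 (not isolated)
Conditions: MsCl, Et3N, CH2Cl2, 0 °C; then DBU, 0 °C → rt (short)
Reagents that add atoms: none
Why: Mesylation and E1cB elimination complete the aldol condensation and converge both diastereomers on the more stable (E)-enoate with C11 trans to the ester.

**Step 14**
Reactants: 19 methyl (12E)-15,15-dimethoxy-6β,7β-(isopropylidenedioxy)labda-8,12-dien-16-oate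
Product: 20 (12E)-15,15-dimethoxy-6β,7β-(isopropylidenedioxy)labda-8,12-dien-16-ol
Conditions: DIBAL-H (2.5 equiv), CH2Cl2, −78 °C; Rochelle salt
Reagents that add atoms: none
Why: DIBAL-H 1,2-reduction of the enoate gives the allylic alcohol, and the acetal and acetonide are inert to it.

**Step 15**
Reactants: 20 (12E)-15,15-dimethoxy-6β,7β-(isopropylidenedioxy)labda-8,12-dien-16-ol
Product: 21 (12R,13R)-12,13-epoxy-15,15-dimethoxy-6β,7β-(isopropylidenedioxy)labd-8-en-16-ol
Conditions: Ti(OiPr)4 (10 mol%), D-(−)-diethyl tartrate (12 mol%), t-BuOOH (decane), 4 Å MS, CH2Cl2, −20 °C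
Reagents that add atoms: tert-butyl hydroperoxide CC(C)(C)OO
Why: Sharpless asymmetric epoxidation with D-(−)-DET delivers oxygen to the face of the (E)-allylic alcohol that gives the (12R,13R)-epoxide and so sets C13, while the Δ8 alkene is not an allylic alcohol and is not touched.

**Step 16**
Reactants: 21 (12R,13R)-12,13-epoxy-15,15-dimethoxy-6β,7β-(isopropylidenedioxy)labd-8-en-16-ol
Product: 22 (13R)-15,15-dimethoxy-6β,7β-(isopropylidenedioxy)labd-8-ene-13,16-diol
Conditions: LiAlH4, THF, 0 °C → rt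
Reagents that add atoms: none
Why: Hydride opens the epoxide by SN2 attack at the secondary C12 rather than the fully substituted C13, so the C13–O bond and its (13R) configuration are kept.

**Step 17**
Reactants: 22 (13R)-15,15-dimethoxy-6β,7β-(isopropylidenedioxy)labd-8-ene-13,16-diol
Product: 24 (13R)-15,16-epoxylabd-8-ene-6β,7β,13,15-tetrol (lactol; C15 anomer mixture), via open-chain hydroxy aldehyde 23 (not isolated)
Conditions: AcOH/THF/H2O 3:1:1, 40 °C
Reagents that add atoms: water O
Why: Mild acid hydrolysis removes the dimethyl acetal and the acetonide, and the freed C15 aldehyde is trapped by the 16-OH as the five-membered lactol.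

**Step 18**
Reactants: 24 (13R)-15,16-epoxylabd-8-ene-6β,7β,13,15-tetrol
Product: 25 (13R)-6β,13,15-trihydroxy-15,16-epoxylabd-8-en-7-one (lactol)
Conditions: activated MnO2 (20 equiv), CH2Cl2, rt
Reagents that add atoms: none
Why: MnO2 oxidises only the allylic 7-OH to the enone; the hindered axial 6β-OH and tertiary 13-OH stay, and C6 is not epimerised under neutral conditions.

**Step 19**
Reactants: 25 (13R)-6β,13,15-trihydroxy-15,16-epoxylabd-8-en-7-one
Product: 26 (13R)-6β,13-dihydroxy-7-oxolabd-8-en-15,16-olide (CNP0324736.1)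
Conditions: TEMPO (20 mol%), PhI(OAc)2 (1.5 equiv), CH2Cl2, rt
Reagents that add atoms: none
Why: TEMPO/PhI(OAc)2 oxidation converts the lactol into the γ-lactone, while the hindered secondary 6β-OH and the tertiary 13-OH are not oxidised.

**Compound list**
1 | (+)-sclareolide (13,14,15,16-tetranorlabdan-8α,12-olide) | C[C@]12CCCC([C@@H]1CC[C@@]3([C@@H]2CC(=O)O3)C)(C)C | starting material
2 | 13,14,15,16-tetranorlabdane-8α,12-diol | C[C@]12CCCC([C@@H]1CC[C@@]([C@@H]2CCO)(C)O)(C)C | intermediate
3 | 8α-hydroxy-13,14,15,16-tetranorlabdan-12-yl pivalate | C[C@]12CCCC([C@@H]1CC[C@@]([C@@H]2CCOC(=O)C(C)(C)C)(C)O)(C)C | intermediate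
4 | 13,14,15,16-tetranorlabd-8-en-12-yl pivalate | CC1=C(CCOC(=O)C(C)(C)C)[C@@]2(C)CCCC(C)(C)[C@@H]2CC1 | intermediate
5 | 7-oxo-13,14,15,16-tetranorlabd-8-en-12-yl pivalate | CC1=C(CCOC(=O)C(C)(C)C)[C@@]2(C)CCCC(C)(C)[C@@H]2CC1=O | intermediate
6 | lithium 12-(pivaloyloxy)-13,14,15,16-tetranorlabda-6,8-dien-7-olate (lithium dienolate) | [Li+].CC1=C(CCOC(=O)C(C)(C)C)[C@@]2(C)CCCC(C)(C)[C@@H]2C=C1[O-] | intermediate
7 | 7-(tert-butyldimethylsilyloxy)-13,14,15,16-tetranorlabda-6,8-dien-12-yl pivalate | CC1=C(CCOC(=O)C(C)(C)C)[C@@]2(C)CCCC(C)(C)[C@@H]2C=C1O[Si](C)(C)C(C)(C)C | intermediate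
8 | 6α-boranyl-7β-(tert-butyldimethylsilyloxy)-13,14,15,16-tetranorlabd-8-en-12-yl pivalate (6α-alkylborane) | CC1=C(CCOC(=O)C(C)(C)C)[C@@]2(C)CCCC(C)(C)[C@@H]2[C@@H](B)[C@@H]1O[Si](C)(C)C(C)(C)C | intermediate
9 | 6α-hydroxy-7β-(tert-butyldimethylsilyloxy)-13,14,15,16-tetranorlabd-8-en-12-yl pivalate | CC1=C(CCOC(=O)C(C)(C)C)[C@@]2(C)CCCC(C)(C)[C@@H]2[C@@H](O)[C@@H]1O[Si](C)(C)C(C)(C)C | intermediate
10 | 6-oxo-7β-(tert-butyldimethylsilyloxy)-13,14,15,16-tetranorlabd-8-en-12-yl pivalate | CC1=C(CCOC(=O)C(C)(C)C)[C@@]2(C)CCCC(C)(C)[C@@H]2C(=O)[C@@H]1O[Si](C)(C)C(C)(C)C | intermediate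
11 | 7β-(tert-butyldimethylsilyloxy)-13,14,15,16-tetranorlabd-8-ene-6β,12-diol | CC1=C(CCO)[C@@]2(C)CCCC(C)(C)[C@@H]2[C@H](O)[C@@H]1O[Si](C)(C)C(C)(C)C | intermediate
12 | 13,14,15,16-tetranorlabd-8-ene-6β,7β,12-triol | CC1=C(CCO)[C@@]2(C)CCCC(C)(C)[C@@H]2[C@H](O)[C@@H]1O | intermediate
13 | 6β,7β-(isopropylidenedioxy)-13,14,15,16-tetranorlabd-8-en-12-ol | CC1=C(CCO)[C@@]2(C)CCCC(C)(C)[C@@H]2[C@H](OC(C)(C)O3)[C@@H]13 | intermediate
14 | 6β,7β-(isopropylidenedioxy)-13,14,15,16-tetranorlabd-8-en-12-al | CC1=C(CC=O)[C@@]2(C)CCCC(C)(C)[C@@H]2[C@H](OC(C)(C)O3)[C@@H]13 | intermediate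
15 | methyl 4,4-dimethoxybutanoate | COC(=O)CCC(OC)OC | starting material
16 | lithium 1,4,4-trimethoxybut-1-en-1-olate (lithium ester enolate of 15) | [Li+].[O-]C(OC)=CCC(OC)OC | intermediate
17 | methyl 12-hydroxy-15,15-dimethoxy-6β,7β-(isopropylidenedioxy)labd-8-en-16-oate (C12/C13 mixture) | CC1=C(CC(O)C(CC(OC)OC)C(=O)OC)[C@@]2(C)CCCC(C)(C)[C@@H]2[C@H](OC(C)(C)O3)[C@@H]13 | intermediate
18 | methyl 12-(methylsulfonyloxy)-15,15-dimethoxy-6β,7β-(isopropylidenedioxy)labd-8-en-16-oate (C12 mesylate) | CC1=C(CC(OS(C)(=O)=O)C(CC(OC)OC)C(=O)OC)[C@@]2(C)CCCC(C)(C)[C@@H]2[C@H](OC(C)(C)O3)[C@@H]13 | intermediate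
19 | methyl (12E)-15,15-dimethoxy-6β,7β-(isopropylidenedioxy)labda-8,12-dien-16-oate | CC1=C(C/C=C(\CC(OC)OC)C(=O)OC)[C@@]2(C)CCCC(C)(C)[C@@H]2[C@H](OC(C)(C)O3)[C@@H]13 | intermediate
20 | (12E)-15,15-dimethoxy-6β,7β-(isopropylidenedioxy)labda-8,12-dien-16-ol | CC1=C(C/C=C(\CC(OC)OC)CO)[C@@]2(C)CCCC(C)(C)[C@@H]2[C@H](OC(C)(C)O3)[C@@H]13 | intermediate
21 | (12R,13R)-12,13-epoxy-15,15-dimethoxy-6β,7β-(isopropylidenedioxy)labd-8-en-16-ol | CC1=C(C[C@H]4O[C@]4(CC(OC)OC)CO)[C@@]2(C)CCCC(C)(C)[C@@H]2[C@H](OC(C)(C)O3)[C@@H]13 | intermediate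
22 | (13R)-15,15-dimethoxy-6β,7β-(isopropylidenedioxy)labd-8-ene-13,16-diol | CC1=C(CC[C@@](O)(CC(OC)OC)CO)[C@@]2(C)CCCC(C)(C)[C@@H]2[C@H](OC(C)(C)O3)[C@@H]13 | intermediate
23 | (13R)-6β,7β,13,16-tetrahydroxylabd-8-en-15-al (open-chain hydroxy aldehyde) | CC1=C(CC[C@@](O)(CC=O)CO)[C@@]2(C)CCCC(C)(C)[C@@H]2[C@H](O)[C@@H]1O | intermediate
24 | (13R)-15,16-epoxylabd-8-ene-6β,7β,13,15-tetrol (lactol, C15 anomers) | CC1=C(CC[C@]4(O)COC(O)C4)[C@@]2(C)CCCC(C)(C)[C@@H]2[C@H](O)[C@@H]1O | intermediate
25 | (13R)-6β,13,15-trihydroxy-15,16-epoxylabd-8-en-7-one (lactol, C15 anomers) | CC1=C(CC[C@]4(O)COC(O)C4)[C@@]2(C)CCCC(C)(C)[C@@H]2[C@H](O)C1=O | intermediate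
26 | (13R)-6β,13-dihydroxy-7-oxolabd-8-en-15,16-olide (CNP0324736.1) | CC1=C(CC[C@]2(O)COC(=O)C2)[C@@]2(C)CCCC(C)(C)[C@@H]2[C@H](O)C1=O | target

**Totals**
Total step count: 19. Longest linear sequence: 19 steps (1 → 26); fragment 15 is purchased.

**Three steps most likely to fail, with fallbacks**

Step 6 (hydroboration of the silyl dienol ether). The risks are competing reaction at the conjugated diene and elimination of the β-silyloxy borane. The fallback sets out from 5 and comes back at 9 without any hydroboration. The potassium dienolate of 5 (KHMDS, THF, −78 °C) is hydroxylated with 2-(phenylsulfonyl)-3-phenyloxaziridine from the open α-face to give 6α-hydroxy-7-oxo-13,14,15,16-tetranorlabd-8-en-12-yl pivalate F1. Luche reduction (NaBH4, CeCl3·7H2O, MeOH, −40 °C, hydride from the α-face) gives 6α,7β-dihydroxy-13,14,15,16-tetranorlabd-8-en-12-yl pivalate F2. Its less hindered allylic 7β-OH is monosilylated (TBSCl, imidazole, DMF, 0 °C) to give 9.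

Step 12 (aldol with the β,γ-unsaturated aldehyde). The risks are enolisation or conjugation of 14 by the basic ester enolate, and later isomerisation of the skipped diene during the DBU elimination of step 13. The fallback sets out from 14 (with 15) and comes back at 19, replacing the aldol/dehydration pair by an olefination. Ester 15 is C-phosphorylated (LDA 2.2 equiv, ClP(O)(OEt)2, THF, −78 °C → rt, via the enol phosphate and 1,3-phosphorus shift) to give methyl 2-(diethoxyphosphoryl)-4,4-dimethoxybutanoate F3. F3 is condensed with 14 under mild Masamune–Roush Horner–Wadsworth–Emmons conditions (LiCl, DBU, MeCN, 0 °C) to give the (E)-enoate 19 directly; the minor Z isomer is removed by chromatography.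

Step 17 (global acid hydrolysis). The risks are acid-induced dehydration of the tertiary-hydroxy lactol towards a furan and ionisation of the allylic 7-OH. The fallback sets out from 22 and comes back at 26 by unmasking the two acetals one after the other. PPTS in wet acetone at rt hydrolyses only the dimethyl acetal (assisted by the 16-OH) to give the acetonide lactol (13R)-6β,7β-(isopropylidenedioxy)-15,16-epoxylabd-8-ene-13,15-diol F4. TEMPO/PhI(OAc)2 oxidation gives the acetonide lactone (13R)-13-hydroxy-6β,7β-(isopropylidenedioxy)labd-8-en-15,16-olide F5. The acetonide is then removed on the robust lactone (CeCl3·7H2O, oxalic acid, MeCN, rt) to give (13R)-6β,7β,13-trihydroxylabd-8-en-15,16-olide F6. MnO2 oxidation of the allylic 7-OH of F6 gives 26.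

**Further compounds**
F1 | step 6 | 6α-hydroxy-7-oxo-13,14,15,16-tetranorlabd-8-en-12-yl pivalate | CC1=C(CCOC(=O)C(C)(C)C)[C@@]2(C)CCCC(C)(C)[C@@H]2[C@@H](O)C1=O
F2 | step 6 | 6α,7β-dihydroxy-13,14,15,16-tetranorlabd-8-en-12-yl pivalate | CC1=C(CCOC(=O)C(C)(C)C)[C@@]2(C)CCCC(C)(C)[C@@H]2[C@@H](O)[C@@H]1O
F3 | step 12 | methyl 2-(diethoxyphosphoryl)-4,4-dimethoxybutanoate | CCOP(=O)(OCC)C(CC(OC)OC)C(=O)OC
F4 | step 17 | (13R)-6β,7β-(isopropylidenedioxy)-15,16-epoxylabd-8-ene-13,15-diol | CC1=C(CC[C@]4(O)COC(O)C4)[C@@]2(C)CCCC(C)(C)[C@@H]2[C@H](OC(C)(C)O3)[C@@H]13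
F5 | step 17 | (13R)-13-hydroxy-6β,7β-(isopropylidenedioxy)labd-8-en-15,16-olide | CC1=C(CC[C@]4(O)COC(=O)C4)[C@@]2(C)CCCC(C)(C)[C@@H]2[C@H](OC(C)(C)O3)[C@@H]13
F6 | step 17 | (13R)-6β,7β,13-trihydroxylabd-8-en-15,16-olide | CC1=C(CC[C@]4(O)COC(=O)C4)[C@@]2(C)CCCC(C)(C)[C@@H]2[C@H](O)[C@@H]1O
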